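A direct plan would buy ring B as 5-bromo-2-methoxyphenol A1 and grow ring A on its oxygen from an open chain.
O-Alkylation, Michael addition, decarboxylation and Dieckmann closure would give the 2-aryloxycyclohexane-1,3-dione A2, which would be turned into the β-bromo enone A3.
Selenenylation and selenoxide elimination would aromatise A3 to the phenol A4; two brominations would give A5, and O-demethylation would end the route.
Its weakest stretch would be the chain assembly and ring closure up to A2: four operations for a ring that holds no more information than a commercial bromocatechol.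
The aromatisation of A3 would be left to chance: a lithium amide would have to deprotonate C6 of a vinylogous acyl bromide and spare C3 and C4, and selenium would be spent only to gain a benzene ring.
The double bromination of A4 would be the step least welcome on late material: the second bromine, due ortho to OH on a ring already twice brominated, could as well enter the methoxy ring para to the ether oxygen.

**Plan of the new route**

Numbering: ring A is the tribromophenol ring (C1 OH, C2 ether O, Br at C3, C4, C6); ring B is the bromophenol ring (C1' ether O, C2' OH, C5' Br).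
The retrosynthesis cuts the C2'–O bond back to a C2'–CHO bond (Baeyer–Villiger), then the C4–Br bond, then the ether bond O–C1' of ring B; the two C–O bonds of ring A are bought, not made.
The enabling feature: without Br at C4, ring A is twofold-symmetric 3,6-dibromocatechol 1, with its oxygens at C1 and C2 flanked by Br at C6 and C3, so either hydroxyl may be arylated. On ring B the OH at C2' is ortho to C1' and para to Br at C5', the pattern in which a formyl group at C2' activates fluoride at C1', as in 4-bromo-2-fluorobenzaldehyde 2.
Both rings are bought aromatic; the ether bond forms first, ring A then takes its last bromine, and ring B gets its hydroxyl last.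
No ring is built from a chain and nothing is aromatised; the single bromination meets one open position para to OH while the formyl group deactivates ring B.

Key step: step 1

Remark: 3,6-dibromocatechol 1 is taken as a catalogue compound. A base-induced shift of the carbonyl-activated aryl group between the two ring-A oxygens (Smiles rearrangement) is degenerate in symmetric ether 3 but not in 4, so after step 1 the ring-A hydroxyl is kept protonated (buffered or acidic media only) as long as ring B carries its carbonyl group.

**Route**

Step 1
Reactants: 1 3,6-dibromobenzene-1,2-diol (3,6-dibromocatechol); 2 4-bromo-2-fluorobenzaldehyde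
Product: 3 4-bromo-2-(3,6-dibromo-2-hydroxyphenoxy)benzaldehyde
Conditions: 1 (2.0 equiv), K2CO3 (2.2 equiv), degassed DMF, Ar, 2 added slowly, 70 °C; then 1 M HCl
Reagents that add atoms: none
Why: Nucleophilic aromatic substitution (SNAr) by addition–elimination: the monophenoxide of 1 adds to the fluorine-bearing carbon of 2 to give a Meisenheimer complex whose charge is taken up by the ortho formyl group, and fluoride leaves. The closest known reaction type is the diaryl ether synthesis from phenols and 2-fluorobenzaldehydes with K2CO3 in a dipolar aprotic solvent, which also accepts 2,6-disubstituted phenoxides. No ring is closed and no stereocentre is formed. Three selectivities are needed: between the two hydroxyls of 1, which its symmetry makes equivalent; between one and two arylations, secured by the excess of 1 and by the low nucleophilicity of the remaining phenoxide of 3, which is flanked by bromine and the new aryloxy group; and between fluoride ortho and bromide para to the formyl group, where fluoride should be displaced far faster at 70 °C. The step should fix the whole oxygen pattern of the target in latent form and three of its four bromines from two simple benzenes.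

Step 2
Reactants: 3 4-bromo-2-(3,6-dibromo-2-hydroxyphenoxy)benzaldehyde
Product: 4 4-bromo-2-(2,3,5-tribromo-6-hydroxyphenoxy)benzaldehyde
Conditions: Br2 (1.05 equiv), NaOAc (1.2 equiv), AcOH, 15 °C → rt
Reagents that add atoms: bromine, BrBr
Why: Electrophilic aromatic bromination in which the free hydroxyl of ring A directs to its para position C4, the only open ortho/para site because both ortho positions carry bromine and the aryloxy group, while ring B is deactivated by the formyl group and the aldehyde should survive Br2 in buffered acetic acid as it does in brominations of hydroxybenzaldehydes.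

Step 3
Reactants: 4 4-bromo-2-(2,3,5-tribromo-6-hydroxyphenoxy)benzaldehyde
Product: 6 3,4,6-tribromo-2-(5-bromo-2-hydroxyphenoxy)phenol, via aryl formate 5 (not isolated)
Conditions: mCPBA (1.5 equiv), CH2Cl2, 0 °C → rt; Na2S2O3 wash; then HCl (cat.), MeOH, rt
Reagents that add atoms: meta-chloroperoxybenzoic acid (mCPBA), OOC(=O)c1cccc(Cl)c1
Why: Baeyer–Villiger oxidation of an ortho-aryloxybenzaldehyde (Dakin-type), in which the peracid adds to the formyl group and the aryl group, made electron-rich at the migrating carbon by the ortho ether oxygen, migrates in the Criegee intermediate to give formate 5, which acid-catalysed methanolysis should cleave without touching the diaryl ether or any C–Br bond.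

**Compound list**

1 | 3,6-dibromobenzene-1,2-diol (3,6-dibromocatechol) | Oc1c(Br)ccc(Br)c1O | starting material
2 | 4-bromo-2-fluorobenzaldehyde | O=Cc1ccc(Br)cc1F | starting material
3 | 4-bromo-2-(3,6-dibromo-2-hydroxyphenoxy)benzaldehyde | O=Cc1ccc(Br)cc1Oc1c(O)c(Br)ccc1Br | intermediate
4 | 4-bromo-2-(2,3,5-tribromo-6-hydroxyphenoxy)benzaldehyde | O=Cc1ccc(Br)cc1Oc1c(O)c(Br)cc(Br)c1Br | intermediate
5 | 4-bromo-2-(2,3,5-tribromo-6-hydroxyphenoxy)phenyl formate (not isolated) | O=COc1ccc(Br)cc1Oc1c(O)c(Br)cc(Br)c1Br | intermediate
6 | 3,4,6-tribromo-2-(5-bromo-2-hydroxyphenoxy)phenol (achiral) | Oc1ccc(Br)cc1Oc1c(O)c(Br)cc(Br)c1Br | target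

Total step count: 3. Longest linear sequence: 3 steps (1 → 3 → 4 → 6; 2 enters in step 1).

**Steps most likely to fail**

Step 3. In the Criegee intermediate the hydrogen could migrate in place of the aryl group, because the migrating ring carries bromine and an electron-poor aryloxy group; the formyl group would then be over-oxidised to a carboxylic acid and the hydroxyl of ring B would be lost. The fallback exchanges the latent hydroxyl for an acetyl group, where only a methyl group competes with the aryl group. It sets out from compound 1. SNAr with 1-(4-bromo-2-fluorophenyl)ethan-1-one F1 under the conditions of step 1 at 90 °C should give 1-[4-bromo-2-(3,6-dibromo-2-hydroxyphenoxy)phenyl]ethan-1-one F2. NBS in MeCN should brominate ring A para to its hydroxyl to give 1-[4-bromo-2-(2,3,5-tribromo-6-hydroxyphenoxy)phenyl]ethan-1-one F3. Baeyer–Villiger oxidation with trifluoroperacetic acid (from trifluoroacetic anhydride and H2O2·urea, Na2HPO4, CH2Cl2, 0 °C) should give 4-bromo-2-(2,3,5-tribromo-6-hydroxyphenoxy)phenyl acetate F4. Acid-catalysed methanolysis (HCl cat., MeOH) comes back to the route at compound 6.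

Step 1. The catechol could be arylated twice, the phenoxide could also displace the bromide para to the formyl group and start oligomers, or the catecholate could be oxidised by traces of air. The fallback uses a nucleophile with a single hydroxyl and gives up the symmetry argument. It sets out from compound 2. SNAr with 2-bromo-6-methoxyphenol F5 (K2CO3, DMF, 80 °C) should give 4-bromo-2-(2-bromo-6-methoxyphenoxy)benzaldehyde F6. BBr3 in CH2Cl2 (−78 °C → 0 °C) should cleave the methyl ether to 4-bromo-2-(2-bromo-6-hydroxyphenoxy)benzaldehyde F7. Bromination para and ortho to the freed hydroxyl (Br2 2.1 equiv, NaOAc, AcOH) comes back to the route at compound 4.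

Step 2. Substitution of the twice-brominated phenol ring could be slow enough for bromine to oxidise the formyl group or to attack ring B para to the ether oxygen. The fallback removes the formyl group first and draws the ring selectivity from acidity instead of from a deactivating group. It sets out from compound 3. mCPBA in CH2Cl2 should give 4-bromo-2-(3,6-dibromo-2-hydroxyphenoxy)phenyl formate F8, and methanolysis (HCl cat., MeOH) should give 3,6-dibromo-2-(5-bromo-2-hydroxyphenoxy)phenol F9. With one equivalent of NaOH in aqueous MeOH only the more acidic ring-A hydroxyl, flanked by bromine and the aryloxy group, should ionise. Br2 (1.0 equiv) at 0 °C should then attack this phenoxide at its only open para position, which comes back to the route at compound 6.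

**Further compounds**

F1 | step 3 | 1-(4-bromo-2-fluorophenyl)ethan-1-one | CC(=O)c1ccc(Br)cc1F
F2 | step 3 | 1-[4-bromo-2-(3,6-dibromo-2-hydroxyphenoxy)phenyl]ethan-1-one | CC(=O)c1ccc(Br)cc1Oc1c(O)c(Br)ccc1Br
F3 | step 3 | 1-[4-bromo-2-(2,3,5-tribromo-6-hydroxyphenoxy)phenyl]ethan-1-one | CC(=O)c1ccc(Br)cc1Oc1c(O)c(Br)cc(Br)c1Br
F4 | step 3 | 4-bromo-2-(2,3,5-tribromo-6-hydroxyphenoxy)phenyl acetate | CC(=O)Oc1ccc(Br)cc1Oc1c(O)c(Br)cc(Br)c1Br
F5 | step 1 | 2-bromo-6-methoxyphenol | COc1cccc(Br)c1O
F6 | step 1 | 4-bromo-2-(2-bromo-6-methoxyphenoxy)benzaldehyde | COc1cccc(Br)c1Oc1cc(Br)ccc1C=O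
F7 | step 1 | 4-bromo-2-(2-bromo-6-hydroxyphenoxy)benzaldehyde | Oc1cccc(Br)c1Oc1cc(Br)ccc1C=O
F8 | step 2 | 4-bromo-2-(3,6-dibromo-2-hydroxyphenoxy)phenyl formate | O=COc1ccc(Br)cc1Oc1c(O)c(Br)ccc1Br
F9 | step 2 | 3,6-dibromo-2-(5-bromo-2-hydroxyphenoxy)phenol | Oc1ccc(Br)cc1Oc1c(O)c(Br)ccc1Br
A1 | direct plan | 5-bromo-2-methoxyphenol | COc1ccc(Br)cc1O
A2 | direct plan | 2-(5-bromo-2-methoxyphenoxy)cyclohexane-1,3-dione | O=C1CCCC(=O)C1Oc1cc(Br)ccc1OC
A3 | direct plan | 3-bromo-2-(5-bromo-2-methoxyphenoxy)cyclohex-2-en-1-one | O=C1CCCC(Br)=C1Oc1cc(Br)ccc1OC
A4 | direct plan | 3-bromo-2-(5-bromo-2-methoxyphenoxy)phenol | Oc1cccc(Br)c1Oc1cc(Br)ccc1OC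
A5 | direct plan | 3,4,6-tribromo-2-(5-bromo-2-methoxyphenoxy)phenol | Oc1c(Br)cc(Br)c(Br)c1Oc1cc(Br)ccc1OC
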